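**Plan**

Chain atoms are numbered C1–C12 from the arene-bound CH2 to the furan-bound CH2.
- Cuts: C9–C10 (sp3–sp2, key); then C1–C2 together with C3–CH3 (methylalumination/benzylation of a terminal alkyne); then C4–C5 (propargylation of a dienal); the furan is traced back to a butenolide.
- Enabling feature: C9 is homoallylic to the C6=C7(CH3) alkene, so C8–C9 can be carried as a vinyl group on C7. In that 3-methyl-1,3-diene only the monosubstituted C8=C9 bond accepts 9-BBN, and C10, the unsubstituted end of C10=C11, can carry iodine.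
- Forward: arene bromide 3 and the C4–C9 dienynol 8 give the western diene 10; the furan ring is made aromatic from a butenolide and extended to the alkenyl iodide 17; the halves are joined at C9–C10 and the two aryl pivalates are removed last.
- Stereochemistry: C5 (S) from (S)-TRIP-catalysed propargylboration; C6=C7 (E) is bought in with the enynol; C2=C3 and C10=C11 (E) come from syn methylalumination followed by stereoretentive substitution.

Key step: step 9

Assumption: 4-methylfuran-2(5H)-one, (2E)-3-methylpent-2-en-4-yn-1-ol and 2,6-dimethylhydroquinone are taken as commercial; CIP analysis of the given SMILES gives S at C5. (S)-TRIP is (S)-3,3'-bis(2,4,6-triisopropylphenyl)-1,1'-binaphthyl-2,2'-diyl hydrogen phosphate.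

**Route**

Step 1
Reactants: 1 2,6-dimethylbenzene-1,4-diol
Product: 2 2,6-dimethyl-1,4-phenylene bis(2,2-dimethylpropanoate)
Conditions: PivCl (2.5 equiv), Et3N (3 equiv), DMAP (10 mol%), CH2Cl2, 0 °C to rt
Reagents that add atoms: pivaloyl chloride, CC(C)(C)C(Cl)=O
Why: DMAP-catalysed O-acylation of both phenols gives pivalates that deactivate the ring for the radical bromination, should resist AlMe3 and aqueous phosphate, and fall to hydride at the end.

Step 2
Reactants: 2 2,6-dimethyl-1,4-phenylene bis(2,2-dimethylpropanoate)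
Product: 3 2-(bromomethyl)-6-methyl-1,4-phenylene bis(2,2-dimethylpropanoate)
Conditions: NBS (1.0 equiv), AIBN (5 mol%), PhCF3, 80 °C
Reagents that add atoms: N-bromosuccinimide, O=C1CCC(=O)N1Br
Why: Wohl–Ziegler benzylic bromination acts on two symmetry-equivalent methyl groups, so one bromination gives a single constitutional isomer, while one equivalent of NBS limits the dibromide and the acyloxy groups suppress ring bromination.

Step 3
Reactants: 4 (2E)-3-methylpent-2-en-4-yn-1-ol
Product: 5 (2E)-3-methylpenta-2,4-dien-1-ol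
Conditions: H2 (1 atm), Pd/CaCO3 poisoned with Pb(OAc)2, quinoline, EtOAc, 0 °C, stopped after 1 equiv H2
Reagents that add atoms: none
Why: Lindlar semihydrogenation turns the terminal alkyne into the vinyl group that becomes C8=C9 and leaves the E-trisubstituted C6=C7 alkene untouched.

Step 4
Reactants: 5 (2E)-3-methylpenta-2,4-dien-1-ol
Product: 6 (2E)-3-methylpenta-2,4-dienal
Conditions: activated MnO2 (15 equiv), CH2Cl2, rt; filtered, used as a cold solution
Reagents that add atoms: none
Why: MnO2 oxidation of a primary allylic alcohol stops at the aldehyde and, being neutral, should not isomerise the E-alkene.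

Step 5
Reactants: 6 (2E)-3-methylpenta-2,4-dienal; 7 allenylboronic acid pinacol ester
Product: 8 (4S,5E)-6-methylocta-5,7-dien-1-yn-4-ol
Conditions: (S)-TRIP (5 mol%), 4 Å MS, toluene, 0 °C; aq. NaHCO3 work-up
Reagents that add atoms: none
Why: Chiral phosphoric acid-catalysed propargylboration (SE2' addition through a six-membered chair transition state) sets C5, the (S)-catalyst being chosen because the (R)-catalyst is recalled to give (R)-carbinols from aryl and alkenyl aldehydes, whose CIP ranking matches that at C5.

Step 6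
Reactants: 8 (4S,5E)-6-methylocta-5,7-dien-1-yn-4-ol; 3 2-(bromomethyl)-6-methyl-1,4-phenylene bis(2,2-dimethylpropanoate)
Product: 10 2-[(2E,5S,6E)-5-hydroxy-3,7-dimethylnona-2,6,8-trien-1-yl]-6-methyl-1,4-phenylene bis(2,2-dimethylpropanoate), via alkenylalane 9 (not isolated)
Conditions: AlMe3 (3.5 equiv), Cp2ZrCl2 (0.25 equiv), CH2Cl2, 0 °C to rt; volatiles removed; then 3, Pd(PPh3)4 (5 mol%), THF, rt
Reagents that add atoms: trimethylaluminium, C[Al](C)C
Why: Negishi carboalumination adds CH3 to C3 and aluminium to C2 in a syn fashion, and palladium-catalysed coupling of the alkenylalane with the benzylic bromide replaces aluminium with retention, which fixes C2=C3 as E while the C5 hydroxyl rides through as its aluminium alkoxide.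

Step 7
Reactants: 11 4-methylfuran-2(5H)-one; 12 3-bromoprop-1-yne
Product: 15 4-methyl-2-(prop-2-yn-1-yl)furan, via allenylmagnesium bromide 13 (not isolated), via lactol 14 (not isolated)
Conditions: 12, Mg, HgCl2 (1 mol%), Et2O, 0 °C; added to 11, THF, −78 °C; then 1 M aq. HCl, 0 °C
Reagents that add atoms: none
Why: 1,2-Addition of the allenyl Grignard reagent to the lactone carbonyl (SE2', propargyl transfer; the β-methyl group blocks conjugate addition) and acid-induced dehydration of the lactol aromatise the ring, so the furan is 2,4-disubstituted by construction.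

Step 8
Reactants: 15 4-methyl-2-(prop-2-yn-1-yl)furan
Product: 17 2-[(2E)-3-iodo-2-methylprop-2-en-1-yl]-4-methylfuran, via alkenylalane 16 (not isolated)
Conditions: AlMe3 (2.5 equiv), Cp2ZrCl2 (0.25 equiv), CH2Cl2, 0 °C to rt; then I2, THF, −30 °C
Reagents that add atoms: trimethylaluminium, C[Al](C)C; iodine, II
Why: Negishi carboalumination (syn, methyl to the internal carbon) followed by iodinolysis of the C–Al bond with retention gives the (E)-2-methyl-1-iodoalkene, i.e. C10=C11 in its final geometry.

Step 9
Reactants: 10 2-[(2E,5S,6E)-5-hydroxy-3,7-dimethylnona-2,6,8-trien-1-yl]-6-methyl-1,4-phenylene bis(2,2-dimethylpropanoate); 17 2-[(2E)-3-iodo-2-methylprop-2-en-1-yl]-4-methylfuran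
Product: 19 2-[(2E,5S,6E,10E)-5-hydroxy-3,7,11-trimethyl-12-(4-methylfuran-2-yl)dodeca-2,6,10-trien-1-yl]-6-methyl-1,4-phenylene bis(2,2-dimethylpropanoate), via B-alkyl-9-BBN adduct 18 (not isolated)
Conditions: 9-BBN (2.5 equiv), THF, 0 °C to rt; then H2O; then 17, Pd(dppf)Cl2 (5 mol%), AsPh3 (10 mol%), 3 M aq. K3PO4, DMF, rt
Reagents that add atoms: none
Why: 9-BBN adds its B–H bond syn across the only monosubstituted alkene of 10 (C8=C9) with boron on terminal C9, and the primary B-alkyl-9-BBN, activated as its hydroxyborate by aqueous K3PO4, transfers the C9 alkyl group to the alkenylpalladium iodide formed by oxidative addition of zerovalent palladium into the C10–I bond of 17; reductive elimination then forms C9–C10. The closest known reaction type is the B-alkyl Suzuki–Miyaura coupling of diene-derived 9-BBN adducts with (E)-2-methyl-1-iodoalkenes, used to assemble the head-to-tail 1,5-dienes of polyprenoids. No ring is closed and no stereocentre is formed; C5 is a spectator. The step needs chemoselective hydroboration, which the steric demand of 9-BBN should secure: the trisubstituted C2=C3 and C6=C7 alkenes are left alone and the reaction stops after one addition because no terminal alkene remains. It also needs both alkene geometries to be kept: C6=C7 is fixed in the diene, C10=C11 is carried over from 17 with retention, and the wide bite angle of dppf favours reductive elimination over β-hydride loss. The furan and the iodide never meet B–H because 17 is added only after excess borane is quenched, and the free C5 hydroxyl merely takes up one equivalent of 9-BBN as a borinate that is hydrolysed in the coupling medium.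

Step 10
Reactants: 19 2-[(2E,5S,6E,10E)-5-hydroxy-3,7,11-trimethyl-12-(4-methylfuran-2-yl)dodeca-2,6,10-trien-1-yl]-6-methyl-1,4-phenylene bis(2,2-dimethylpropanoate)
Product: 20 2-[(2E,5S,6E,10E)-5-hydroxy-3,7,11-trimethyl-12-(4-methylfuran-2-yl)dodeca-2,6,10-trien-1-yl]-6-methylbenzene-1,4-diol
Conditions: LiAlH4 (4 equiv), THF, 0 °C to rt, Ar; degassed aq. potassium sodium tartrate with Na2S2O4
Reagents that add atoms: none
Why: Hydride reduction of the two aryl esters frees both phenols under non-acidic, non-oxidising conditions that should spare the furan, the three alkenes and the allylic alcohol, and the reducing work-up protects the hydroquinone from air.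

**Compound list**

1 | 2,6-dimethylbenzene-1,4-diol | Cc1cc(O)cc(C)c1O | starting material
2 | 2,6-dimethyl-1,4-phenylene bis(2,2-dimethylpropanoate) | Cc1cc(OC(=O)C(C)(C)C)cc(C)c1OC(=O)C(C)(C)C | intermediate
3 | 2-(bromomethyl)-6-methyl-1,4-phenylene bis(2,2-dimethylpropanoate) | BrCc1cc(OC(=O)C(C)(C)C)cc(C)c1OC(=O)C(C)(C)C | intermediate
4 | (2E)-3-methylpent-2-en-4-yn-1-ol | C#C/C(C)=C/CO | starting material
5 | (2E)-3-methylpenta-2,4-dien-1-ol | C=C/C(C)=C/CO | intermediate
6 | (2E)-3-methylpenta-2,4-dienal | C=C/C(C)=C/C=O | intermediate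
7 | allenylboronic acid pinacol ester, 4,4,5,5-tetramethyl-2-(propa-1,2-dien-1-yl)-1,3,2-dioxaborolane | C=C=CB1OC(C)(C)C(C)(C)O1 | starting material
8 | (4S,5E)-6-methylocta-5,7-dien-1-yn-4-ol | C#CC[C@H](O)/C=C(\C)C=C | intermediate
9 | alkenylalane: [(1E,4S,5E)-4-(dimethylalumanyloxy)-2,6-dimethylocta-1,5,7-trien-1-yl]dimethylalumane | C[Al](C)/C=C(\C)C[C@H](O[Al](C)C)/C=C(\C)C=C | intermediate
10 | 2-[(2E,5S,6E)-5-hydroxy-3,7-dimethylnona-2,6,8-trien-1-yl]-6-methyl-1,4-phenylene bis(2,2-dimethylpropanoate) | C=C/C(C)=C/[C@@H](O)C/C(C)=C/Cc1cc(OC(=O)C(C)(C)C)cc(C)c1OC(=O)C(C)(C)C | intermediate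
11 | 4-methylfuran-2(5H)-one | CC1=CC(=O)OC1 | starting material
12 | 3-bromoprop-1-yne | C#CCBr | starting material
13 | allenylmagnesium bromide | C=C=C[Mg]Br | intermediate
14 | lactol: 4-methyl-2-(prop-2-yn-1-yl)-2,5-dihydrofuran-2-ol (racemic; present as its magnesium alkoxide; the centre is lost on aromatisation) | CC1=CC(O)(CC#C)OC1 | intermediate
15 | 4-methyl-2-(prop-2-yn-1-yl)furan | Cc1coc(CC#C)c1 | intermediate
16 | alkenylalane: dimethyl[(1E)-2-methyl-3-(4-methylfuran-2-yl)prop-1-en-1-yl]alumane | C[Al](C)/C=C(\C)Cc1cc(C)co1 | intermediate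
17 | 2-[(2E)-3-iodo-2-methylprop-2-en-1-yl]-4-methylfuran | I/C=C(\C)Cc1cc(C)co1 | intermediate
18 | B-alkyl-9-BBN adduct: 2-[(2E,5S,6E)-9-(9-borabicyclo[3.3.1]nonan-9-yl)-5-(9-borabicyclo[3.3.1]nonan-9-yloxy)-3,7-dimethylnona-2,6-dien-1-yl]-6-methyl-1,4-phenylene bis(2,2-dimethylpropanoate) | C/C(=C\[C@@H](OB1C2CCCC1CCC2)C/C(C)=C/Cc1cc(OC(=O)C(C)(C)C)cc(C)c1OC(=O)C(C)(C)C)CCB1C2CCCC1CCC2 | intermediate
19 | 2-[(2E,5S,6E,10E)-5-hydroxy-3,7,11-trimethyl-12-(4-methylfuran-2-yl)dodeca-2,6,10-trien-1-yl]-6-methyl-1,4-phenylene bis(2,2-dimethylpropanoate) | C/C(=C\[C@@H](O)C/C(C)=C/Cc1cc(OC(=O)C(C)(C)C)cc(C)c1OC(=O)C(C)(C)C)CC/C=C(\C)Cc1cc(C)co1 | intermediate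
20 | 2-[(2E,5S,6E,10E)-5-hydroxy-3,7,11-trimethyl-12-(4-methylfuran-2-yl)dodeca-2,6,10-trien-1-yl]-6-methylbenzene-1,4-diol | C/C(=C\[C@@H](O)C/C(C)=C/Cc1cc(O)cc(C)c1O)CC/C=C(\C)Cc1cc(C)co1 | target

**Count and risks**

Total step count: 10. Longest linear sequence: 6 steps (steps 3, 4, 5, 6, 9, 10, from 4 to 20).

Steps most likely to fail:

1. Step 7. The Grignard reagent may add a second time to the ring-opened hydroxy enone, may deprotonate the butenolide at its γ-position in place of adding, or may transfer an allenyl in place of a propargyl group. Fallback from 11, returning at 17 (step 8 is then not needed): DIBAL-H reduction of 11 and acidic dehydration would give 3-methylfuran F1. Lithiation at the less hindered C5 (n-BuLi, THF) and allylation with (1E)-3-bromo-1-iodo-2-methylprop-1-ene F3 would give 17 directly. F3 would come from prop-2-yn-1-ol by methylalumination/iodination to (2E)-3-iodo-2-methylprop-2-en-1-ol F2, then CBr4/PPh3. The weakness of this fallback is incomplete C5 over C2 selectivity in the metalation, so the regioisomers would have to be separated.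

2. Step 6. The Al/Zr medium may carbometalate the conjugated diene or ionise the dienylic C5–O bond, and in the palladium stage methyl may be transferred in place of the alkenyl group. Fallback from 8 and 3, returning at 10: silylation of 8 (TBSCl, imidazole) would give tert-butyl(dimethyl){[(4S,5E)-6-methylocta-5,7-dien-1-yn-4-yl]oxy}silane F4. Methylalumination and iodinolysis would give the isolable alkenyl iodide tert-butyl{[(1E,4S,5E)-1-iodo-2,6-dimethylocta-1,5,7-trien-4-yl]oxy}dimethylsilane F5. Zinc insertion into 3 (Zn dust, LiCl, THF) would give {[2,5-bis(2,2-dimethylpropanoyloxy)-3-methylphenyl]methyl}zinc bromide F6. Negishi coupling of F5 with F6 (Pd(OAc)2, SPhos) would give the silyl ether of 10, F7, and Bu4NF/AcOH would return 10. The polarity of the C1–C2 coupling is thereby reversed and no free aluminium alkoxide or excess AlMe3 meets palladium.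

3. Step 5. Enantiofacial discrimination may be low for this β,β-disubstituted dienal, an uncatalysed background addition may erode it further, and the recalled sense of induction would in any case need confirmation by MTPA ester analysis. Fallback from 6, returning at 8: Barbier propargylation of 6 with 3-bromoprop-1-yne 12 and zinc (THF, aq. NH4Cl) would give the racemic alcohol rac-(5E)-6-methylocta-5,7-dien-1-yn-4-ol F8. Lipase-catalysed kinetic resolution (Candida antarctica lipase B, vinyl acetate, MTBE) should then acylate the R enantiomer, by the empirical size rule for secondary alcohols, to (4R,5E)-6-methylocta-5,7-dien-1-yn-4-yl acetate F9. Unreacted (S)-alcohol 8 would be separated by chromatography; at most half of F8 can be used.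

**Further compounds**

F1 | step 7 | 3-methylfuran | Cc1ccoc1
F2 | step 7 | (2E)-3-iodo-2-methylprop-2-en-1-ol | OC/C(C)=C/I
F3 | step 7 | (1E)-3-bromo-1-iodo-2-methylprop-1-ene | BrC/C(C)=C/I
F4 | step 6 | tert-butyl(dimethyl){[(4S,5E)-6-methylocta-5,7-dien-1-yn-4-yl]oxy}silane | C#CC[C@H](O[Si](C)(C)C(C)(C)C)/C=C(\C)C=C
F5 | step 6 | tert-butyl{[(1E,4S,5E)-1-iodo-2,6-dimethylocta-1,5,7-trien-4-yl]oxy}dimethylsilane | I/C=C(\C)C[C@H](O[Si](C)(C)C(C)(C)C)/C=C(\C)C=C
F6 | step 6 | {[2,5-bis(2,2-dimethylpropanoyloxy)-3-methylphenyl]methyl}zinc bromide | Br[Zn]Cc1cc(OC(=O)C(C)(C)C)cc(C)c1OC(=O)C(C)(C)C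
F7 | step 6 | 2-[(2E,5S,6E)-5-{[tert-butyl(dimethyl)silyl]oxy}-3,7-dimethylnona-2,6,8-trien-1-yl]-6-methyl-1,4-phenylene bis(2,2-dimethylpropanoate) | C=C/C(C)=C/[C@@H](O[Si](C)(C)C(C)(C)C)C/C(C)=C/Cc1cc(OC(=O)C(C)(C)C)cc(C)c1OC(=O)C(C)(C)C
F8 | step 5 | rac-(5E)-6-methylocta-5,7-dien-1-yn-4-ol | C#CCC(O)/C=C(\C)C=C
F9 | step 5 | (4R,5E)-6-methylocta-5,7-dien-1-yn-4-yl acetate | C#CC[C@@H](OC(C)=O)/C=C(\C)C=C
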